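**Assumption:** the sense of induction of the chiral gold catalyst in step 4 cannot be predicted with certainty; the ligand enantiomer that gives (1S,5R,6S)-7 is used.

## Retrosynthetic overview

1. Target ⇐ lactone opening, loss of CO2 and equilibration α to the ketone from a cis-fused α-aroyl 3,7-dioxabicyclo[3.3.0]octan-2-one; the lactone carbonyl is a traceless tether and its ring oxygen becomes the CH2OH.
2. That bicycle ⇐ (3+2) annulation of formaldehyde across the donor–acceptor bond of an aryl-cyclopropane-fused keto lactone; inversion at the benzylic carbon turns the trans cyclopropane into the 2,3-cis tetrahydrofuran.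
3. Cyclopropane-fused lactone ⇐ enantioselective gold-catalysed alkyne oxidation / intramolecular cyclopropanation of an achiral cinnamyl arylpropiolate; γ-lactone and cyclopropane close together and three stereocentres are set.
4. Ester ⇐ (E)-3,4-dimethoxycinnamyl alcohol (from methyl 3,4-dimethoxycinnamate) + 3-(3,4,5-trimethoxyphenyl)propiolic acid (from 5-iodo-1,2,3-trimethoxybenzene and propiolic acid).
5. Ring order: γ-lactone and cyclopropane together → tetrahydrofuran (cyclopropane consumed) → lactone opened and its carbonyl excised.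

## Route

Step 1
Reactants: 1 methyl (E)-3-(3,4-dimethoxyphenyl)prop-2-enoate
Product: 2 (E)-3-(3,4-dimethoxyphenyl)prop-2-en-1-ol
Conditions: i-Bu2AlH (2.3 equiv), CH2Cl2, −78 → 0 °C; aq. potassium sodium tartrate
Reagents that add atoms: none
Why: Hydride reduction of the ester with diisobutylaluminium hydride stops at the allylic alcohol and leaves the E double bond untouched; no stereocentre is formed.

Step 2
Reactants: 3 5-iodo-1,2,3-trimethoxybenzene; 4 prop-2-ynoic acid (propiolic acid)
Product: 5 3-(3,4,5-trimethoxyphenyl)prop-2-ynoic acid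
Conditions: Pd(PPh3)4 (2.5 mol %), DBU (2.4 equiv), DMSO, 30 °C; then 1 M HCl
Reagents that add atoms: none
Why: Copper-free Sonogashira coupling of the aryl iodide with the DBU salt of propiolic acid joins the terminal alkyne carbon to the ring, and the absence of copper and heat keeps the arylpropiolic acid from decarboxylating.

Step 3
Reactants: 2 (E)-3-(3,4-dimethoxyphenyl)prop-2-en-1-ol; 5 3-(3,4,5-trimethoxyphenyl)prop-2-ynoic acid
Product: 6 (E)-3-(3,4-dimethoxyphenyl)prop-2-en-1-yl 3-(3,4,5-trimethoxyphenyl)prop-2-ynoate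
Conditions: DCC (1.1 equiv), DMAP (5 mol %), CH2Cl2, 0 → 23 °C
Reagents that add atoms: none
Why: Steglich esterification joins the two halves under neutral conditions that tolerate the ynoate and the electron-rich allylic alcohol; no stereocentre is formed.

Step 4
Reactants: 6 (E)-3-(3,4-dimethoxyphenyl)prop-2-en-1-yl 3-(3,4,5-trimethoxyphenyl)prop-2-ynoate
Product: 7 (1S,5R,6S)-6-(3,4-dimethoxyphenyl)-1-(3,4,5-trimethoxybenzoyl)-3-oxabicyclo[3.1.0]hexan-2-one (aryl on C6 trans to the lactone CH2, i.e. exo)
Conditions: DTBM-SEGPHOS(AuCl)2 (2.5 mol %, with the ligand enantiomer that gives 7), AgNTf2 (5 mol %), 8-methylquinoline N-oxide (1.3 equiv, added over 4 h), 4 Å MS, ClCH2CH2Cl, 0 → 23 °C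
Reagents that add atoms: 8-methylquinoline N-oxide, Cc1cccc2ccc[n+]([O-])c12
Why: Proposed new method: cationic monovalent gold activates the ynoate so that the N-oxide adds at the aryl-bearing β-carbon, N–O cleavage leaves a gold carbene flanked by the new aryl ketone and the ester, and this carbene cyclopropanates the tethered E-styrene, closing the γ-lactone and the cyclopropane together (aryl exo from the E geometry, C1 fixed by the ring fusion, absolute sense from the chiral bisphosphine); the closest known reaction type is the gold-catalysed N-oxide oxidation/cyclopropanation of 1,6-enynes and N-allyl propiolamides, including enantioselective ether-tethered cases.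

Step 5
Reactants: 7 (1S,5R,6S)-6-(3,4-dimethoxyphenyl)-1-(3,4,5-trimethoxybenzoyl)-3-oxabicyclo[3.1.0]hexan-2-one
Product: 8 (1R,5R,6R)-6-(3,4-dimethoxyphenyl)-1-(3,4,5-trimethoxybenzoyl)-3,7-dioxabicyclo[3.3.0]octan-2-one (cis-fused; aryl on C6 cis to the lactone CH2, i.e. endo)
Conditions: Sn(OTf)2 (10 mol %), monomeric CH2O (ca. 5 equiv, cracked from paraformaldehyde into CH2Cl2), 4 Å MS, CH2Cl2, −45 → −20 °C
Reagents that add atoms: formaldehyde, C=O
Why: Lewis-acid-catalysed (3+2) annulation of a donor–acceptor cyclopropane with an aldehyde: the tin-chelated keto lactone polarises the C1–C6 bond, the formaldehyde oxygen attacks the benzylic C6 in an SN2-like way with inversion, and the enolate closes on the oxocarbenium carbon on the only face the cis ring fusion allows, so the exo aryl of 7 becomes the endo aryl of 8 (the 2,3-cis relationship of the target).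

Step 6
Reactants: 8 (1R,5R,6R)-6-(3,4-dimethoxyphenyl)-1-(3,4,5-trimethoxybenzoyl)-3,7-dioxabicyclo[3.3.0]octan-2-one
Product: 11 [(3S,4R,5R)-5-(3,4-dimethoxyphenyl)-4-(hydroxymethyl)oxolan-3-yl](3,4,5-trimethoxyphenyl)methanone, via hydroxy keto acid 9 (not isolated), via all-cis keto alcohol 10 (not isolated)
Conditions: LiOH·H2O (2.0 equiv), THF/H2O 3:1, 0 °C; AcOH to pH 5, 45 °C; then crude, DBU (0.3 equiv), THF, 23 °C
Reagents that add atoms: none
Why: Saponification of the strained α-acyl lactone gives a β-keto acid that decarboxylates on mild acidification, and base epimerisation through the enolate of the aryl ketone places the aroyl group trans to the neighbouring CH2OH (thermodynamic control), while the C2 and C3 centres of the ring are not touched.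

## Compound list

1 | methyl (E)-3-(3,4-dimethoxyphenyl)prop-2-enoate | COC(=O)/C=C/c1ccc(OC)c(OC)c1 | starting material
2 | (E)-3-(3,4-dimethoxyphenyl)prop-2-en-1-ol | OC/C=C/c1ccc(OC)c(OC)c1 | intermediate
3 | 5-iodo-1,2,3-trimethoxybenzene | COc1cc(I)cc(OC)c1OC | starting material
4 | prop-2-ynoic acid (propiolic acid) | OC(=O)C#C | starting material
5 | 3-(3,4,5-trimethoxyphenyl)prop-2-ynoic acid | COc1cc(C#CC(=O)O)cc(OC)c1OC | intermediate
6 | (E)-3-(3,4-dimethoxyphenyl)prop-2-en-1-yl 3-(3,4,5-trimethoxyphenyl)prop-2-ynoate | COc1ccc(/C=C/COC(=O)C#Cc2cc(OC)c(OC)c(OC)c2)cc1OC | intermediate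
7 | (1S,5R,6S)-6-(3,4-dimethoxyphenyl)-1-(3,4,5-trimethoxybenzoyl)-3-oxabicyclo[3.1.0]hexan-2-one | COc1ccc([C@@H]2[C@H]3COC(=O)[C@@]23C(=O)c4cc(OC)c(OC)c(OC)c4)cc1OC | intermediate
8 | (1R,5R,6R)-6-(3,4-dimethoxyphenyl)-1-(3,4,5-trimethoxybenzoyl)-3,7-dioxabicyclo[3.3.0]octan-2-one | COc1ccc([C@@H]2OC[C@]3(C(=O)c4cc(OC)c(OC)c(OC)c4)C(=O)OC[C@H]23)cc1OC | intermediate
9 | (3R,4R,5R)-5-(3,4-dimethoxyphenyl)-4-(hydroxymethyl)-3-(3,4,5-trimethoxybenzoyl)oxolane-3-carboxylic acid (formed as its lithium salt, not isolated) | COc1ccc([C@@H]2OC[C@](C(=O)c3cc(OC)c(OC)c(OC)c3)(C(=O)O)[C@@H]2CO)cc1OC | intermediate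
10 | [(3R,4R,5R)-5-(3,4-dimethoxyphenyl)-4-(hydroxymethyl)oxolan-3-yl](3,4,5-trimethoxyphenyl)methanone (all-cis C3 epimer of the target, not isolated) | COc1ccc([C@@H]2OC[C@H](C(=O)c3cc(OC)c(OC)c(OC)c3)[C@@H]2CO)cc1OC | intermediate
11 | [(3S,4R,5R)-5-(3,4-dimethoxyphenyl)-4-(hydroxymethyl)oxolan-3-yl](3,4,5-trimethoxyphenyl)methanone, equal to (2R,3R,4S)-2-(3,4-dimethoxyphenyl)-3-(hydroxymethyl)-4-(3,4,5-trimethoxybenzoyl)tetrahydrofuran | COc1ccc([C@@H]2OC[C@@H](C(=O)c3cc(OC)c(OC)c(OC)c3)[C@@H]2CO)cc1OC | target

## Count and risks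

Total step count: 6. Longest linear sequence: 5 (steps 1, 3, 4, 5, 6); step 2 is the side branch.

**Step 4 (most at risk).** The ester must reach its reactive conformer before the carbene is oxidised a second time, the gold cation may open the very electron-rich donor–acceptor cyclopropane, and the enantioselectivity of an ester-tethered case is untested.
Fallback, setting out from 2 and coming back at 7: 2 is transesterified with commercial ethyl 3-oxo-3-(3,4,5-trimethoxyphenyl)propanoate (DMAP cat., toluene, reflux, ethanol distilled off) to give (E)-3-(3,4-dimethoxyphenyl)prop-2-en-1-yl 3-oxo-3-(3,4,5-trimethoxyphenyl)propanoate F1. Regitz diazo transfer with 4-acetamidobenzenesulfonyl azide and Et3N in MeCN gives (E)-3-(3,4-dimethoxyphenyl)prop-2-en-1-yl 2-diazo-3-oxo-3-(3,4,5-trimethoxyphenyl)propanoate F2. Asymmetric intramolecular cyclopropanation of this acceptor/acceptor diazo ester by divalent cobalt metalloradical catalysis with the chiral amidoporphyrin complex [Co(3,5-DitBu-ChenPhyrin)] (toluene, 23 °C; alternatively Rh2(S-PTTL)4) then gives 7. The carbene is made from a diazo group instead of from the alkyne.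

**Step 5.** Formaldehyde is a weak oxygen nucleophile and polymerises, ionisation at the dimethoxybenzylic carbon would erode the inversion and give the C6 epimer, and closure by the ketone oxygen (Cloke–Wilson type) competes.
Fallback, setting out from 7 and coming back at 8: the cyclopropane is opened with water (Yb(OTf)3 cat., MeCN/H2O, 0 °C) in an SN2-type ring opening with inversion to give (4R)-4-[(R)-(3,4-dimethoxyphenyl)(hydroxy)methyl]-3-(3,4,5-trimethoxybenzoyl)oxolan-2-one F3 (C3 epimers interconvert through the enol). Paraformaldehyde with catalytic Sc(OTf)3 in CH2Cl2 at 0 °C then converts the benzylic hydroxyl into its O–CH2 oxocarbenium ion, which the enol of the β-keto lactone captures on the same face to close the tetrahydrofuran and give 8. The C6–O bond is made first and separately, so the carbon–carbon closure no longer has to outrun polymerisation.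

**Step 6.** Hydroxide may attack the ketone (retro-Claisen loss of the aroyl group), the hydroxy acid may relactonise faster than it decarboxylates, and base may open the ring by β-alkoxide elimination.
Fallback, setting out from 8 and coming back at 10: NaOMe (cat.) in MeOH at 0 °C cleaves the non-enolisable β-keto lactone by retro-Claisen attack at the ketone to give (1R,5R,6R)-6-(3,4-dimethoxyphenyl)-3,7-dioxabicyclo[3.3.0]octan-2-one F4. Commercial 3,4,5-trimethoxyphenylmagnesium bromide (1.05 equiv, THF, −78 °C) adds once to the lactone carbonyl and, after aqueous NH4Cl, gives the all-cis keto alcohol 10. This is epimerised to 11 with DBU as in the last stage of step 6. The aroyl group is removed on purpose and put back on the lactone carbonyl, so no decarboxylation is needed.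

## Further compounds

F1 | step 4 | (E)-3-(3,4-dimethoxyphenyl)prop-2-en-1-yl 3-oxo-3-(3,4,5-trimethoxyphenyl)propanoate | COc1ccc(/C=C/COC(=O)CC(=O)c2cc(OC)c(OC)c(OC)c2)cc1OC
F2 | step 4 | (E)-3-(3,4-dimethoxyphenyl)prop-2-en-1-yl 2-diazo-3-oxo-3-(3,4,5-trimethoxyphenyl)propanoate | COc1ccc(/C=C/COC(=O)C(=[N+]=[N-])C(=O)c2cc(OC)c(OC)c(OC)c2)cc1OC
F3 | step 5 | (4R)-4-[(R)-(3,4-dimethoxyphenyl)(hydroxy)methyl]-3-(3,4,5-trimethoxybenzoyl)oxolan-2-one | COc1ccc([C@H](O)[C@H]2COC(=O)C2C(=O)c3cc(OC)c(OC)c(OC)c3)cc1OC
F4 | step 6 | (1R,5R,6R)-6-(3,4-dimethoxyphenyl)-3,7-dioxabicyclo[3.3.0]octan-2-one | COc1ccc([C@@H]2OC[C@@H]3C(=O)OC[C@H]23)cc1OC
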